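**Retrosynthetic overview**
1. Target ⇒ (−)-xyloketal B + an (S)-2-isopropenyl-dihydrobenzofuran-5-yl methanol; the last bond is ArCH2–Ar, made by dehydrative Friedel–Crafts benzylation at the only free aromatic CH.
2. Xyloketal B ⇒ phloroglucinol (from resorcinol by C–H borylation/oxidation) + 2 × [(4R)-2,4-dimethyl-4,5-dihydrofuran-3-yl]methanol; Friedel–Crafts alkylation/ketalisation closes both pyran rings.
3. Dihydrofuran alcohol ⇒ ester ⇒ key ring expansion (3 → 5) of a (2S)-1-acetyl-2-methylcyclopropane carboxylate ⇒ methyl acetoacetate + (R)-propylene cyclic sulfate.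
4. Benzylic alcohol ⇒ (S)-5-bromo-2-isopropenyl-2,3-dihydrobenzofuran ⇒ asymmetric Pd heteroannulation of 4-bromo-2-iodophenol with isoprene.
5. Ring order: cyclopropane → dihydrofuran (the later tetrahydrofuran rings); dihydrobenzofuran in a separate branch; then the two ketal pyran rings on the phloroglucinol core; benzylation last.

Assumption: (4R)-4-methyl-1,3,2-dioxathiolane 2,2-dioxide is taken as commercially available; CIP analysis of the given SMILES gives R at all six ketal-unit centres and S at the dihydrobenzofuran C2.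

**Route**

Step 1
Reactants: 1 methyl acetoacetate; 2 (4R)-4-methyl-1,3,2-dioxathiolane 2,2-dioxide
Product: 4 methyl (2S)-1-acetyl-2-methylcyclopropane-1-carboxylate (C1 epimer mixture), via sulfate monoester 3 (not isolated)
Conditions: NaH (2.2 equiv), DME, 0 °C then 80 °C
Reagents that add atoms: none
Why: Double alkylation of a β-keto ester by a cyclic sulfate (Gao–Sharpless-type cyclopropanation): C-alkylation at the primary carbon, then 3-exo-tet SN2 closure at the secondary sulfate with inversion sets C2 as S, and the C1 epimers do not matter because C1 becomes sp2 in step 2.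

Step 2
Reactants: 4 methyl (2S)-1-acetyl-2-methylcyclopropane-1-carboxylate
Product: 5 methyl (4R)-2,4-dimethyl-4,5-dihydrofuran-3-carboxylate
Conditions: DABCO (20 mol%), DMSO, 110 °C
Reagents that add atoms: none
Why: Proposed new method: an amine-catalysed Cloke–Wilson ring expansion with distal-bond selectivity, in which DABCO opens the doubly activated cyclopropane by SN2 at the unhindered CH2 (a tertiary amine cannot readily attack the methyl-bearing carbon) and the ketone-enolate oxygen then displaces the ammonium group by 5-exo-tet O-alkylation, so the C–CH2 bond is exchanged for an O–CH2 bond, the CH(CH3) centre is never touched (2S cyclopropane gives 4R dihydrofuran) and strain release drives the reaction; the closest known reaction type is the DABCO- or halide-catalysed Cloke–Wilson rearrangement of 2-aryl or 2-vinyl acylcyclopropanes, where the substituted carbon is attacked, together with homoconjugate SN2 opening of electrophilic cyclopropanes.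

Step 3
Reactants: 5 methyl (4R)-2,4-dimethyl-4,5-dihydrofuran-3-carboxylate
Product: 6 [(4R)-2,4-dimethyl-4,5-dihydrofuran-3-yl]methanol
Conditions: LiAlH4, Et2O, 0 °C; NaOH (Fieser) work-up; used crude at once
Reagents that add atoms: none
Why: 1,2-Hydride reduction of the vinylogous carbonate ester to the allylic alcohol, with a basic work-up that keeps the acid-labile enol ether and the remote stereocentre intact.

Step 4
Reactants: 7 resorcinol
Product: 10 phloroglucinol (benzene-1,3,5-triol), via bis-boryl ether 8 (not isolated), via tris-boryl arene 9 (not isolated)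
Conditions: [Ir(OMe)(cod)]2 (1.5 mol%), dtbpy (3 mol%), HBpin (5 equiv), THF, 80 °C; then Oxone, acetone/H2O, rt
Reagents that add atoms: Oxone (potassium peroxymonosulfate), [K+].[O-]S(=O)(=O)OO
Why: One-pot Ir-catalysed C–H borylation/oxidation: the phenols are masked in situ as O–Bpin ethers, steric control directs borylation to C5 (the only CH not ortho to a substituent), and the C–B bond is oxidised to C–OH.

Step 5
Reactants: 10 phloroglucinol; 6 [(4R)-2,4-dimethyl-4,5-dihydrofuran-3-yl]methanol (2.1 equiv)
Product: 12 (−)-xyloketal B, via mono-ketal diol 11 (not isolated)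
Conditions: BF3·OEt2 (20 mol%), MgSO4, Et2O, 0 °C
Reagents that add atoms: none
Why: Friedel–Crafts alkylation/ketalisation cascade, run twice: the allylic oxocarbenium ion from 6 alkylates the arene and the neighbouring phenol closes the cis-fused bicyclic ketal under thermodynamic control with the ArCH2 group anti to the C3 methyl (3a R, 9a R from the 4R centre), the angular bis-adduct being the favoured regioisomer.

Step 6
Reactants: 13 4-bromophenol
Product: 14 4-bromo-2-iodophenol
Conditions: NIS (1.05 equiv), TsOH·H2O (10 mol%), MeCN, rt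
Reagents that add atoms: N-iodosuccinimide, O=C1CCC(=O)N1I
Why: Electrophilic aromatic iodination ortho to the hydroxyl group, the para position being blocked.

Step 7
Reactants: 14 4-bromo-2-iodophenol; 15 isoprene (3 equiv)
Product: 16 (2S)-5-bromo-2-(prop-1-en-2-yl)-2,3-dihydro-1-benzofuran
Conditions: Pd2(dba)3 (2.5 mol%), chiral sulfinamide–monophosphine ligand (TY-Phos type, antipode giving 2S; 6 mol%), K2CO3 (2 equiv), toluene, 50 °C, sealed tube
Reagents that add atoms: none
Why: Larock-type heteroannulation (Heck carbopalladation at the less hindered vinyl terminus, then asymmetric Tsuji–Trost C–O closure of the π-allyl palladium) in which the ligand sets C2 as S and the C–I bond undergoes oxidative addition in preference to C–Br.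

Step 8
Reactants: 16 (2S)-5-bromo-2-(prop-1-en-2-yl)-2,3-dihydro-1-benzofuran
Product: 18 [(2S)-2-(prop-1-en-2-yl)-2,3-dihydro-1-benzofuran-5-yl]methanol, via aldehyde 17 (not isolated)
Conditions: n-BuLi, THF, −78 °C; DMF, −78 → 0 °C; then NaBH4, MeOH, 0 °C
Reagents that add atoms: N,N-dimethylformamide, CN(C)C=O
Why: Bromine–lithium exchange, formylation of the aryllithium with DMF and in situ borohydride reduction, none of which touches the C2 stereocentre or the isopropenyl group at low temperature.

Step 9
Reactants: 12 (−)-xyloketal B (1.2 equiv); 18 [(2S)-2-(prop-1-en-2-yl)-2,3-dihydro-1-benzofuran-5-yl]methanol (added slowly)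
Product: 19 target compound
Conditions: HFIP/CH2Cl2 (1:4), 0 °C → rt
Reagents that add atoms: none
Why: HFIP-promoted dehydrative Friedel–Crafts benzylation: the p-alkoxybenzylic cation is captured at the single unsubstituted, triply oxygen-activated carbon of 12, with no acid strong enough to open the ketals or protonate the isopropenyl group, so no stereocentre is affected.

**Compound list**
1 | methyl acetoacetate | CC(=O)CC(=O)OC | starting material
2 | (4R)-4-methyl-1,3,2-dioxathiolane 2,2-dioxide | C[C@@H]1COS(=O)(=O)O1 | starting material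
3 | sodium (2R)-4-acetyl-5-methoxy-5-oxopentan-2-yl sulfate | COC(=O)C(C(C)=O)C[C@@H](C)OS(=O)(=O)[O-].[Na+] | intermediate (not isolated)
4 | methyl (2S)-1-acetyl-2-methylcyclopropane-1-carboxylate (C1 epimers) | C[C@H]1CC1(C(C)=O)C(=O)OC | intermediate
5 | methyl (4R)-2,4-dimethyl-4,5-dihydrofuran-3-carboxylate | C[C@H]1COC(C)=C1C(=O)OC | intermediate
6 | [(4R)-2,4-dimethyl-4,5-dihydrofuran-3-yl]methanol | C[C@H]1COC(C)=C1CO | intermediate
7 | resorcinol | Oc1cccc(O)c1 | starting material
8 | 1,3-bis[(4,4,5,5-tetramethyl-1,3,2-dioxaborolan-2-yl)oxy]benzene | CC1(C)OB(Oc2cccc(OB3OC(C)(C)C(C)(C)O3)c2)OC1(C)C | intermediate (not isolated)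
9 | 2-{3,5-bis[(pinacolboryl)oxy]phenyl}-4,4,5,5-tetramethyl-1,3,2-dioxaborolane | CC1(C)OB(Oc2cc(OB3OC(C)(C)C(C)(C)O3)cc(c2)B2OC(C)(C)C(C)(C)O2)OC1(C)C | intermediate (not isolated)
10 | phloroglucinol | Oc1cc(O)cc(O)c1 | intermediate
11 | (3R,3aR,9aR)-3,9a-dimethyl-3,3a,4,9a-tetrahydro-2H-furo[2,3-b]chromene-5,7-diol | Oc1cc(O)c2c(c1)O[C@@]1(C)OC[C@H](C)[C@H]1C2 | intermediate (not isolated)
12 | (−)-xyloketal B (angular bis-ketal, both units 3R,3aR,9aR, one free OH, one free aromatic CH) | Oc1cc2O[C@@]3(C)OC[C@H](C)[C@H]3Cc2c2O[C@@]3(C)OC[C@H](C)[C@H]3Cc12 | intermediate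
13 | 4-bromophenol | Oc1ccc(Br)cc1 | starting material
14 | 4-bromo-2-iodophenol | Oc1ccc(Br)cc1I | intermediate
15 | isoprene | C=CC(C)=C | starting material
16 | (2S)-5-bromo-2-(prop-1-en-2-yl)-2,3-dihydro-1-benzofuran | C=C(C)[C@@H]1Cc2cc(Br)ccc2O1 | intermediate
17 | (2S)-2-(prop-1-en-2-yl)-2,3-dihydro-1-benzofuran-5-carbaldehyde | C=C(C)[C@@H]1Cc2cc(C=O)ccc2O1 | intermediate (not isolated)
18 | [(2S)-2-(prop-1-en-2-yl)-2,3-dihydro-1-benzofuran-5-yl]methanol | C=C(C)[C@@H]1Cc2cc(CO)ccc2O1 | intermediate
19 | target: xyloketal B carrying the [(2S)-2-(prop-1-en-2-yl)-2,3-dihydro-1-benzofuran-5-yl]methyl group on its former free aromatic carbon | C=C(C)[C@@H]1Cc2cc(Cc3c(O)c4c(c5c3O[C@@]3(C)OC[C@H](C)[C@H]3C5)O[C@@]3(C)OC[C@H](C)[C@H]3C4)ccc2O1 | target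

**Totals and risks**
Total steps: 9. Longest linear sequence: 5 (steps 1, 2, 3, 5, 9).

Most likely to fail:

Step 2 (the proposed ring expansion). The amine may open the cyclopropane at the methyl-bearing carbon (giving the 5-methyl isomer), the ring-opened zwitterion may eliminate, or step 1 may already have delivered too little cyclopropane through competing O-closure. The fallback uses known chemistry, sets out from 1 and comes back at 5, bypassing steps 1 and 2. Commercial methyl (R)-lactate is converted with Tf2O/2,6-lutidine into methyl (2R)-2-(trifluoromethylsulfonyloxy)propanoate F1. The sodium enolate of 1 displaces the triflate by SN2 with inversion to give dimethyl (3R)-2-acetyl-3-methylbutanedioate F2. The β-keto ester is masked as its sodium enolate (NaH) while LiBH4 reduces the other ester, and acidic work-up lactonises the product to (4R)-3-acetyl-4-methyloxolan-2-one F3. HCl in methanol then effects the Korte acyl-lactone rearrangement to 5.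

Step 5 (bis-annulation). The reaction is statistical: mono-, bis- and tris-adducts, the regioisomeric bis-ketal and C3a/C9a epimers all lower the yield of 12. The fallback reverses the order of the two couplings; it sets out from 10 and 18 and comes back at 19, replacing steps 5 and 9. Phloroglucinol 10 (4 equiv) is benzylated by 18 in HFIP to 2-{[(2S)-2-(prop-1-en-2-yl)-2,3-dihydro-1-benzofuran-5-yl]methyl}benzene-1,3,5-triol F4. F4 has only two free aromatic positions, so treatment with 6 (2.5 equiv), BF3·OEt2 (cat.), MgSO4 in Et2O at −20 to 0 °C cannot over-alkylate and gives 19 directly; the isomer with the free hydroxyl para to the benzyl group is removed by chromatography.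

Step 7 (asymmetric heteroannulation). The risks are incomplete I/Br chemoselectivity, the 2-methyl-2-vinyl regioisomer and insufficient ee with an iodophenol. The fallback sets the stereocentre by epoxidation instead; it sets out from 13 and comes back at 16. The sodium salt of 13 is ortho-C-prenylated (NaH, prenyl bromide, toluene) to 4-bromo-2-(3-methylbut-2-en-1-yl)phenol F5, which is silylated (TBSCl, imidazole) to [4-bromo-2-(3-methylbut-2-en-1-yl)phenoxy](tert-butyl)dimethylsilane F6. Shi epoxidation (Oxone, pH 10.5), with the fructose-derived ketone enantiomer that delivers the R epoxide, gives {4-bromo-2-[((2R)-3,3-dimethyloxiran-2-yl)methyl]phenoxy}(tert-butyl)dimethylsilane F7. TBAF frees the phenoxide, which opens the epoxide 5-exo-tet with inversion to 2-[(2S)-5-bromo-2,3-dihydro-1-benzofuran-2-yl]propan-2-ol F8. Burgess dehydration then gives 16.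

Further compounds
F1 | step 2 | methyl (2R)-2-(trifluoromethylsulfonyloxy)propanoate | COC(=O)[C@@H](C)OS(=O)(=O)C(F)(F)F
F2 | step 2 | dimethyl (3R)-2-acetyl-3-methylbutanedioate | COC(=O)[C@H](C)C(C(C)=O)C(=O)OC
F3 | step 2 | (4R)-3-acetyl-4-methyloxolan-2-one | C[C@H]1COC(=O)C1C(C)=O
F4 | step 5 | 2-{[(2S)-2-(prop-1-en-2-yl)-2,3-dihydro-1-benzofuran-5-yl]methyl}benzene-1,3,5-triol | C=C(C)[C@@H]1Cc2cc(Cc3c(O)cc(O)cc3O)ccc2O1
F5 | step 7 | 4-bromo-2-(3-methylbut-2-en-1-yl)phenol | CC(C)=CCc1cc(Br)ccc1O
F6 | step 7 | [4-bromo-2-(3-methylbut-2-en-1-yl)phenoxy](tert-butyl)dimethylsilane | CC(C)=CCc1cc(Br)ccc1O[Si](C)(C)C(C)(C)C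
F7 | step 7 | {4-bromo-2-[((2R)-3,3-dimethyloxiran-2-yl)methyl]phenoxy}(tert-butyl)dimethylsilane | CC1(C)O[C@@H]1Cc1cc(Br)ccc1O[Si](C)(C)C(C)(C)C
F8 | step 7 | 2-[(2S)-5-bromo-2,3-dihydro-1-benzofuran-2-yl]propan-2-ol | CC(C)(O)[C@@H]1Cc2cc(Br)ccc2O1
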